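**The vessel.** The vessel took free monomer at a steady rate, with protic impurity, initiator and stray impurity also present.

| setting | ash | flask |
|---|---|---|
| free monomer | 0.050 M (fed, over 25 min) | 0.050 M (fed, over 25 min) |
| protic impurity | 0.050 M | 0.0500 M |
| initiator | 4 mol% | 2 mol% |
| stray impurity | 1.3 mM | 1.3 mM |
| remark | run made earlier |  |
| time |  | 25 min |

ash run (percent of the free monomer charged)

| time / min | monomer in chains / % | free monomer / % |
|---|---|---|
| 0.667 | 0 | 2.4 |
| 2.00 | 0 | 8.0 |
| 4.00 | 0 | 16.3 |
| 5.00 | 0 | 20.8 |
| 8.00 | 0.4 | 28.3 |

(standard deviation of a reading: 1 percentage point)

- the average divides the monomer in chains by the number of chains begun, living and dead together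
- the earlier runs were read with a standard deviation of 1 percentage point
- the earlier runs do not show the number of chains; that part of a forecast is a guess
- percentages count the whole charge, also what has not yet gone in
- no earlier run changes the charge of initiator; that part of a forecast is a guess

* average number of monomer units in a chain (chains begun, living or dead) at 25 min
* part of the free monomer that has reacted at 25 min

**First estimate.** In the ash run I subtracted the free monomer and chains found from what had been fed. At 8.00 min this gap was 3.3 percentage points. I laid it on the protic impurity, a pseudo-first-order drain, with a charge equal in both flasks. Early on, the lost fraction of the charge is half the loss number (the drain's rate times the dosing time) times the square of the fed fraction, and this one gap read 0.645.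

**A thin reading.** But that was one gap against a scatter of 1 point, and at 5.00 min the gap was −0.8 points. Fitting both gaps by least squares gave the loss number, the drain's rate times the dosing time, as 0.506.

**The far end.** Under a constant drain, free monomer levels at the inverse of a large loss number, while a small one keeps the early law. The join makes the unreacted fraction at the end of dosing one minus the exponential of minus the number, divided by the number. So I reckoned 21.5 % reacted at the end of dosing.

**A falling drain.** That held the protic impurity constant, yet its charge equals the monomer's. Taking half the end loss off the number gave 0.452 and 19.5 %.

**Chains.** In the flask, initiator was 2 mol% of the charge, less than the stray impurity's 2.60 %. I therefore added nothing for chains and left their length unreckoned, since no run showed their number.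

**The forecast.** The forecast gave 3 % reacted and 1.5 units per chain. Supposing a one-to-one titration, which it called a guess, it held that “everything dies before real growth, so conversion stays tiny and chains hold only a unit or so”. Its conversion stood below mine.

**The result.** The flask gave 17.0 % reacted, against my 19.5 %, and 26.1 units per chain. In the flask at 25.0 min, quenched substrate held 16.6 % of the charge and monomer in chains 0.391 %. The early law, with the loss number read from the ash run, reckoned 6.33 % reacted at 12.5 min, against 4.80 % in the flask.

    free monomer + initiator → living end + monomer in chains (k = 0.0240 /M/s)
    protic impurity + free monomer → quenched substrate (k = 0.00550 /M/s)
    free monomer + living end → monomer in chains + living end, rate k3*[living end]*[free monomer] (k = 0.810 /M/s)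
    initiator + stray impurity → spent initiator (k = 18.0 /M/s)

**A neighbour.** A neighbour had 5 mol% of initiator and all other charges as in the flask, and for its drain I reckoned the same 19.5 % from the loss number. Computed, that neighbour held 15.2 % quenched substrate and 18.0 % monomer in chains at 25.0 min, with 33.2 % reacted.

The readings were computed for substances that don't exist; the scatter is artificial.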